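Early in these runs, exchange on the starting complex is quick, and I want to know what stands much later in two new flasks.

| flask | starting complex | incoming ligand | remark | time |
|---|---|---|---|---|
| Wednesday's | 0.50 mM | 0.37 mM | run made earlier |  |
| Saturday's | 0.50 mM | 0.68 mM | run made earlier |  |
| Tuesday's | 0.50 mM | 0.95 mM | run made earlier |  |
| maple | 0.50 mM | 1.00 mM |  | 4.0 min |
| oak | 0.50 mM | 0.400 mM |  | 4.0 min |

| run | time / s | complex with one exchanged / % | complex with two exchanged / % |
|---|---|---|---|
| Wednesday's | 10.0 | 20 | 1 |
| Wednesday's | 30.0 | 24 | 2 |
| Wednesday's | 60.0 | 20 | 5 |
| Wednesday's | 80.0 | 14 | 1 |
| Wednesday's | 120 | 9 | 5 |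
| Saturday's | 10.0 | 32 | 5 |
| Saturday's | 30.0 | 26 | 11 |
| Saturday's | 60.0 | 15 | 9 |
| Saturday's | 80.0 | 6 | 8 |
| Saturday's | 120 | 3 | 7 |
| Tuesday's | 10.0 | 32 | 11 |
| Tuesday's | 30.0 | 17 | 21 |
| Tuesday's | 60.0 | 5 | 13 |
| Tuesday's | 80.0 | 6 | 12 |
| Tuesday's | 120 | 0 | 17 |

(scatter of a reading: 2 percentage points)

- what was read earlier has a scatter of 2 percentage points, one standard deviation

1. which of these holds the largest part of the starting complex at the end of maple (starting complex / complex with one exchanged / complex with two exchanged)
2. which of these holds the largest part of the starting complex at the end of oak (starting complex / complex with one exchanged / complex with two exchanged)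
3. amount of complex with one exchanged at the end of maple, in percent of the starting complex charged

Tuesday's run looks contradictory. At 10.0 s the complexes with one and two exchanged hold 43.0% of the charge, but at 120 s they hold less, 17.0%, with 1.90 incoming ligand charged per starting complex. A return to starting complex is the obvious reading, so I count turnovers.

If those first readings are all that has left the starting complex, its pseudo-first-order lifetime on Tuesday is 17.8 s, a reading with its scatter. I scale this lifetime from the incoming ligand charged on Tuesday to what remains in maple once each starting complex has taken one. The time divided by that lifetime is the turnover count 7.10 for maple. That leaves 0.0825% starting complex in maple, so I take the lost charge to sit in a form not read, and I expect the complex with two exchanged to lead the three asked in maple, as it stands above the complex with one exchanged at Tuesday's last reading. Oak has 0.800 incoming ligand per starting complex. If each starting complex that reacts takes one incoming ligand, 20.0% stays starting complex in oak, more than either read form at the last reading of Wednesday's run.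

The forecast names starting complex for maple and starting complex for oak, with 0.5% for the complex with one exchanged, holding that “most of the metal is back as starting complex”. Maple gives complex with two exchanged as the largest of the three at 12.2%, with 1.04% starting complex and 0.791% complex with one exchanged; oak gives starting complex at 33.0%.

    starting complex + incoming ligand ⇌ leaving ligand + complex with one exchanged (K = 0.820, k = 100 M⁻¹ s⁻¹)
    complex with one exchanged + incoming ligand ⇌ leaving ligand + complex with two exchanged (K = 16.0, k = 93.0 M⁻¹ s⁻¹)
    complex with two exchanged ⇌ isomer of the product (K = 0.490, k = 0.140 s⁻¹)
    starting complex + complex with two exchanged → side product (k = 270 M⁻¹ s⁻¹)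

In maple 79.9% stands as side product, a form not read and counted as two, and the starting complex in maple is more than the count gave. The neighbouring flask is maple read at 1.0 min. The same count gives it 1.78 turnovers, hence 16.9% starting complex, and that flask holds 10.9%.

The readings were generated by integration with made-up constants.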